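**Assumptions**
- The target has a 2,4-trans-flavan, and from the SMILES I assign it as (2R,4R).
- 2',6'-Dihydroxy-4'-methoxyacetophenone is treated as commercial. It is also one methylation from phloroacetophenone.
- The enantiomer of the chiral acid catalyst in Step 6 is whichever one gives (2R,4R) on screening.

## Retrosynthetic overview
1. The target comes from Claisen–Schmidt condensation of acetophenone **9** with PhCHO. The enone is installed last so it never meets the cationic chemistry.
2. **9** comes from a chiral-Brønsted-acid cascade. It couples racemic flavene **7** with the phloroglucinol-type arene **8**. The cascade opens the flavene to an alkenyl o-quinone methide, adds the arene at C4 enantioselectively, and re-closes the chroman. C2 then settles trans to C4.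
3. **7** comes from a boronate-mediated phenol–enal annulation (oxa-6π) of C2-symmetric diol **5** with cinnamaldehyde. The symmetry removes any regiochemical problem.
4. **5** comes from 5-methoxyresorcinol by directed C2 oxygenation.
5. Rings form in this order: the chromene ring (Step 5, oxa-6π), then the C4–aryl bond and the chroman ring (Step 6, ring-opened, arylated, re-closed).

## Route

**Step 1**
Reactants: 1 (5-methoxybenzene-1,3-diol)
Product: 2 (1,3-bis(methoxymethoxy)-5-methoxybenzene)
Conditions: MOMCl, i-Pr2NEt, CH2Cl2, 0 °C to rt
Reagents that add atoms: MOMCl, COCCl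
Why: Bis-MOM protection masks the phenols and installs two ortho-directing groups; no stereocentre is formed.

**Step 2**
Reactants: 2
Product: 3 (2,6-bis(methoxymethoxy)-4-methoxyphenol)
Conditions: n-BuLi, THF, 0 °C; B(OMe)3, –78 °C to rt; 30% H2O2, 2 M NaOH, 0 °C
Reagents that add atoms: H2O2, OO (source of the new phenolic O). B(OMe)3 is only a mediator and leaves no atoms.
Why: Directed ortho-lithiation occurs at C2, between the two OMOM groups (cooperative chelation), and borylation then oxidative deborylation gives the 2,6-dialkoxyphenol.

**Step 3**
Reactants: 3
Product: 4 (1,3-bis(methoxymethoxy)-2,5-dimethoxybenzene)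
Conditions: MeI, K2CO3, acetone, rt
Reagents that add atoms: MeI, CI
Why: Williamson O-methylation of the phenol installs the C8 methoxy group of the target.

**Step 4**
Reactants: 4
Product: 5 (2,5-dimethoxybenzene-1,3-diol)
Conditions: cat. HCl, MeOH, 50 °C
Reagents that add atoms: none
Why: MOM acetals hydrolyse under mild acid while the aryl methyl ethers survive. The product is a C2-symmetric diol, so either OH can later close the ring to the same product.

**Step 5**
Reactants: 5 (2,5-dimethoxybenzene-1,3-diol), 6 ((E)-cinnamaldehyde)
Product: 7 ((±)-5,8-dimethoxy-2-phenyl-2H-chromen-7-ol)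
Conditions: PhB(OH)2 (1 equiv), EtCO2H (cat.), toluene, reflux, Dean–Stark, N2
Reagents that add atoms: none
Why: In this Pettus-type 2H-chromene synthesis the aryl boronate directs ortho-hydroxyalkylation, then dehydration gives an alkenyl o-quinone methide that closes by oxa-6π electrocyclisation; C2 is deliberately racemic and is set in Step 6.

**Step 6**
Reactants: 7, 8 (1-(2,6-dihydroxy-4-methoxyphenyl)ethanone)
Product: 9 (1-[2,6-dihydroxy-3-((2R,4R)-7-hydroxy-5,8-dimethoxy-2-phenylchroman-4-yl)-4-methoxyphenyl]ethanone)
Conditions: chiral IDPi acid (5 mol%), 8 (3 equiv), toluene, 4 Å MS, –20 °C to rt, 48 h, N2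
Reagents that add atoms: none (8 is a numbered reactant and ends up in the product)
Why: Proposed new method: the strong chiral acid ionises the electron-rich flavene at C2–O1 (7-OH, 5,8-OMe stabilise the cation), giving the 1-(2-hydroxyaryl)-3-phenylallyl cation, i.e. the alkenyl o-quinone methide that is the reverse of the Step 5 closure; this makes the racemic C2 stereocentre freely interconvertible. Within the chiral ion pair, the phloroglucinol-type C-nucleophile 8 adds at C4, which sets C4 enantioselectively, and the same acid then closes the ring by 6-endo Markovnikov hydroalkoxylation of the styrene. That closure goes through a chair-like cation with the 4-aryl pseudo-axial (peri 5-OMe) and the 2-Ph equatorial, which fixes 2,4-trans. The closest known reactions are CPA-catalysed 1,4-additions of phenols to o-quinone methides, acid-catalysed cyclisation of 2-(1,3-diarylallyl)phenols to 2,4-diarylchromans, and IDPi-catalysed alkene hydroarylation. Excess 8 suppresses bis-arylation at its two equivalent C–H sites.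

**Step 7**
Reactants: 9, 10 (benzaldehyde)
Product: 11 (target)
Conditions: 50% aq. KOH, EtOH, rt, 48 h, N2; quench with AcOH to pH ~5
Reagents that add atoms: none (10 is a numbered reactant)
Why: Claisen–Schmidt condensation gives the (E)-chalcone, with the phenols held as phenolates; neither stereocentre is enolisable, so both are retained.

## Compound list
1 | 5-methoxybenzene-1,3-diol | COc1cc(O)cc(O)c1 | starting material
2 | 1,3-bis(methoxymethoxy)-5-methoxybenzene | COCOc1cc(OC)cc(OCOC)c1 | intermediate
3 | 2,6-bis(methoxymethoxy)-4-methoxyphenol | COc1cc(OCOC)c(O)c(OCOC)c1 | intermediate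
4 | 1,3-bis(methoxymethoxy)-2,5-dimethoxybenzene | COc1cc(OCOC)c(OC)c(OCOC)c1 | intermediate
5 | 2,5-dimethoxybenzene-1,3-diol | COc1cc(O)c(OC)c(O)c1 | intermediate
6 | (E)-cinnamaldehyde | O=C/C=C/c1ccccc1 | starting material
7 | (±)-5,8-dimethoxy-2-phenyl-2H-chromen-7-ol | COc1cc(O)c(OC)c2OC(c3ccccc3)C=Cc12 | intermediate
8 | 1-(2,6-dihydroxy-4-methoxyphenyl)ethanone | COc1cc(O)c(C(C)=O)c(O)c1 | starting material
9 | acetophenone–flavan (2R,4R)-trans | COc1cc(O)c(C(C)=O)c(O)c1[C@H]1C[C@H](c2ccccc2)Oc2c(OC)c(O)cc(OC)c21 | intermediate
10 | benzaldehyde | O=Cc1ccccc1 | starting material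
11 | target | COc1cc(O)c(C(=O)/C=C/c2ccccc2)c(O)c1[C@H]1C[C@H](c2ccccc2)Oc2c(OC)c(O)cc(OC)c21 | target

**Total steps:** 7. **Longest linear sequence:** 7 (1 → 2 → 3 → 4 → 5 → 7 → 9 → 11).

## Three steps most likely to fail
1. **Step 6 (enantio- and diastereo-selective cascade).** The acid may simply protonate C3 and give racemic trans product, or add the arene at the styryl terminus instead of C4. Fallback: a stereodefined route from 5. Mitsunobu coupling (PPh3, DIAD) with commercial (S)-1-phenylbut-3-en-1-ol inverts to the (R)-ether at C2. OsO4/NaIO4 then gives the β-aryloxy aldehyde, and TfOH-promoted cyclisation with 8 proceeds through the flavan-4-yl cation with axial (trans) arylation.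
2. **Step 5 (Pettus annulation of the very electron-rich diol).** Double hydroxyalkylation or triarylmethane formation may compete. Fallback: Vilsmeier formylation of 5, which gives a single aldehyde because of the symmetry. Add excess β-styrylMgBr to give the o-hydroxyaryl allylic alcohol, then cyclise to 7 with mild acid through the o-quinone methide.
3. **Step 2 (C2 lithiation and oxygenation).** Lithiation could occur at C4/C6, or the electron-rich phenol could be over-oxidised. Fallback: start from methyl 3,5-dihydroxy-4-methoxybenzoate. Bis-benzylate, reduce with DIBAL to the aldehyde, and run a mCPBA Baeyer–Villiger with hydrolysis to the phenol. Then methylate with MeI and remove the benzyl groups with H2/Pd-C to give 5.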